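All constants stand for no real mixture; no experiment stands behind them.

Over 5.0 s we follow how much target a flask makes when its nucleophile must come in through the gas, with the electrophile fed over different times.

    electrophile + nucleophile ⇌ acid set free + target (K1 = 4.3, k1 = 360 M⁻¹ s⁻¹)
    nucleophile + acid set free ⇌ protonated nucleophile, settled at all times (K2 = 2.4 × 10⁶ M⁻¹)
    gas ⇌ nucleophile, rate k3*(csat - [nucleophile]) (k3 = 0.25 s⁻¹, csat = 1.6 mM)

in all of them: gas 1.6 mM (held); time 5.0 s

| flask | electrophile |
|---|---|
| blue | 5.0 mM (fed, over 0.080 s) |
| green | 5.0 mM (fed, over 0.15 s) |
| teal | 5.0 mM (fed, over 0.30 s) |

- at the start none of nucleophile is dissolved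
- "hardly changes" means that all values lie within two and a half points (for a concentration: within two and a half percent of the largest)
- run time (blue): 5.0 s

- amount of target at the end, in percent of the electrophile charged for blue, green, teal, in this order
- the shape of the row from first to last (falls all the way / rises all the way / falls, then rises / hardly changes / rises, then falls)

- We begin with the ceiling. With no nucleophile dissolved, uptake runs at 0.400 mM s⁻¹, which over 5.0 s comes to 2.00 mM.
- Dissolved nucleophile narrows the gap to saturation, so we work with what stays open. We count two nucleophiles lost per target, one in step 1 and one binding the acid set free. With the electrophile near its charge, the loss is pseudo-first-order with constant 3.60 s⁻¹, larger than 0.25 s⁻¹. Uptake balances this loss when the fraction of csat left unfilled by c(nucleophile), the open gap, is 93.5%.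
- That gap puts c(nucleophile) at 0.104 mM. At this level, protonated nucleophile outnumbers free acid 249 to one, so counting two per target is sound.
- Uptake is therefore 0.374 mM s⁻¹, or 1.87 mM over the run. One target per two nucleophiles gives 18.7% of the charge.
- The weak link is that this pairs every nucleophile taken up, yet 0.104 mM stands unpaired in solution. Taking it off gives 17.7%, our figure for each flask.
- The dissolved level approaches its balance with a time constant of 0.260 s, and several of these, 0.780 s, are still shorter than 5.0 s; the longest feed, 0.30 s, is also shorter than 5.0 s. So we expect a flat row.
- The forecast gives 17.4%, 17.4% and 17.4%, with the shape hardly changes, holding that “each target consumes two nucleophiles because the second traps the released acid”. Our 17.7% stands a little higher.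
- The simulation gives 17.5%, 17.5% and 17.5%, with the shape hardly changes.
- In blue, up to 0.0800 s, electrophile came in while c(nucleophile) rose to 0.0288 mM; after that, uptake and step 1 ran together, and at 5.00 s blue held protonated nucleophile at 0.870 mM beside 83% of its electrophile. Reckoned with that electrophile, the open gap is 92.2%, which puts c(nucleophile) at 0.124 mM, and blue held 0.123 mM. In teal at 2.50 s, with 91.7% of the electrophile left, the gap is 93.0%, which gives 0.113 mM, and teal held 0.112 mM.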